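To the chemist taking over the bench: the north flask holds substrate under a held gas phase, with target forming, and it is to be read at 3.0 h.

| flask | substrate | gas phase | remark | time |
|---|---|---|---|---|
| north | 0.064 M | 2.9 mM (held) | the very flask that is asked about, followed so far |  |
| west | 0.096 M | 2.9 mM (held) | run made earlier |  |
| flask | 0.064 M | 2.9 mM (held) |  | 3.0 h |

| run | time / min | target / % | substrate / % |
|---|---|---|---|
| north | 2.50 | 0 | 100 |
| north | 6.00 | 1 | 93 |
| north | 15.0 | 6 | 94 |
| north | 30.0 | 13 | 83 |
| west | 6.00 | 0 | 97 |
| west | 12.0 | 5 | 94 |
| west | 30.0 | 14 | 90 |
| west | 80.0 | 32 | 67 |

(readings scatter by 2 percentage points)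

- birch: doubling the transfer coefficient of the gas phase, all else as stated
- ash: doubling the saturation concentration of gas phase, all else as stated

- at the start none of the gas is dissolved
- reactions considered so far: gas phase <-> dissolved gas; substrate + dissolved gas -> target; dissolved gas + target -> over-reacted product

1. target at 3.0 h, in percent of the substrate charged
2. the change that raises the amount of target at 3.0 h, in percent of the substrate charged most ("none" if none brings more than 2 percentage points) (birch / ash / none)
3. amount of target at 3.0 h, in percent of the substrate charged, after birch

At 30.0 min the north flask shows 13% target and the west flask, with more substrate, 14%. Since these shares agree, the readings fit a pseudo-first-order fall of c(substrate) in both flasks, and gas transfer appears to keep up. So stirring harder should bring little, and the stirrer can be left alone.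

The useful quantity is the substrate half-life 2.40 h, the time in which substrate halves under the held gas, read from the last west target reading and carrying that reading's scatter. By my own reckoning, the north flask will hold 42.0% substrate at 3.0 h, with slightly less than the remaining 58.0% as target.

The forecast gives 56% target, 59% after birch, and ash as the best change, holding that “Doubling saturation roughly doubles the rate”.

The flask gives 52.9% target, and 53.5% after birch, a gain of 0.53 percentage points. The best change is ash, with a gain of 20 points.

    gas phase ⇌ dissolved gas, rate k1*(csat - [dissolved gas]) (kL = 140 h⁻¹)
    substrate + dissolved gas → target (k = 95.0 M⁻¹ h⁻¹)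
    dissolved gas + target → over-reacted product (k = 8.30 M⁻¹ h⁻¹)

The north flask has not come to rest at 3.0 h: it still holds 44.9% substrate beside 52.9% target, against the 42.0% substrate reckoned from 2.40 h. Read at 12 h, the same flask holds 3.9% substrate, against 3.12% from that half-life, and target stands at 78.2%. Ten times the asked time still changes much: at 30.0 h substrate is down to 0.0275%, over-reacted product has risen from 2.12% to 46.5%, and target is back at 53.5%.

All runs come from a simulation from invented constants; scatter was added.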